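## Structural features

The target is one carbocycle, a cyclohexa-1,3-diene (C1=C2–C3=C4). Its two sp3 carbons C5 and C6 carry a benzoate and a free hydroxyl, and C1 carries a benzoyloxymethyl group (C7). C5 and C6 are the only stereocentres; they are adjacent, both R, and their oxygens are trans. The compound is a protected arene trans-dihydrodiol and is fragile in several ways: loss of water or benzoic acid across C5–C6 gives a benzene ring, both benzoates are allylic, the C5 benzoate can migrate to the C6 hydroxyl, and the diene is open to oxidants and dienophiles. The real difficulty is therefore to reach the diene oxidation level late and gently, and to tell three oxygens apart so that O5 and O7 are benzoylated and O6 is not. The chain C7–C1–C6(O)–C5(O) with trans oxygens corresponds to positions 1 to 4 of D-glucal in the correct absolute sense, and C4=C3–C2 can be a vinyl group on sugar position 5. In such a 5-vinyl glycal the ring oxygen, the enol ether and the vinyl group form an allyl vinyl ether. A [3,3] shift that joins target C1 to C2 turns the pyran ring into the carbocycle and leaves C7 as an aldehyde.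

## Logic of the disconnections

**14 ⇒ 13.** The O6–H bond of 14 is traced back to an O6–Si bond. O6 must be the one oxygen that is not acylated, and a silyl ether carried on it since the sugar stage keeps it apart at no extra cost. This reduces the regiochemical problem of 14 to a per-benzoylation. The forward step must cleave Si–O under mildly acidic fluoride so that the C5 benzoate does not move to O6 and nothing aromatises.

**13 ⇒ 12.** Both acyl C–O bonds (at O5 and at O7) are cut together. Both esters are the same, so one operation installs them, and the precursor is a diol with O6 still masked. The forward step must fully acylate the hindered C5 hydroxyl beside the silyl ether without silyl migration.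

**12 ⇒ 11 ⇒ 10.** The C7–H bond made by hydride and the benzylic C–O bond of the O5 ether are cut. Going back to the aldehyde oxidation level at C7 gives an electron-poor diene, and that is the stage at which a benzyl-type ether can be removed oxidatively without harm to the diene or to an allylic alcohol. The forward steps need 1,2-selective hydride addition and an oxidant that stops at ether cleavage.

**10 ⇒ 8 (through 9) ⇒ 7.** The C1=C2 π bond is removed and replaced by a C1–Se bond, which is then cut. The formyl group activates C1–H for exactly this one dehydrogenation. The diene becomes an isolated alkene and the ring becomes the direct product of a sigmatropic step. The forward steps must functionalise C1 without expelling the β-silyloxy group at C6, and the syn elimination must go toward C2.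

**7 ⇒ 6.** The C1–C2 σ bond is cut and C4 is reconnected to the carbonyl oxygen (retro-Claisen). The carbocycle becomes a pyran whose stereocentres are those of a sugar: C5 and C6 of 7 are sugar positions 4 and 3 of 6. The forward step needs about 240 °C, a reactive conformer with a pseudo-axial vinyl group, and ether groups that survive the heat.

**6 ⇒ 5 ⇒ 4.** The terminal C=C (target C2=C3) is cut into a carbonyl and a one-carbon ylide, and the carbonyl is traced to the primary alcohol. This returns to a plain hexose skeleton. The aldehyde has an α-stereocentre and a β-alkoxy group, so oxidation and olefination must be non-enolising.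

**4 ⇒ 3 ⇒ 2 ⇒ 1.** The benzylic C–H and C–O6 relationship (reductive acetal opening), the O3–Si bond and the two acetal C–O bonds are cut. One cyclic acetal protects sugar O4 and O6 together, and its reductive opening tells them apart, leaving the benzyl-type ether on O4 and the primary hydroxyl free. The forward opening must go toward O6; the bulky silyl ether next to O4 supports this.

## Other disconnections considered

**Alternative 1:** The cut is the C5–C6 bond, reached through the C3–C6 bond of a four-membered ring. In the forward sense the cis cyclobutene A2, with Sc(OTf)3 and a chiral pybox ligand (trivalent scandium), would open conrotatorily to the triene A3, which would close disrotatorily to A1.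
- In its favour: the diene, the C1 carboxyl carbon and the trans pair all come from orbital symmetry in one operation. The silyloxy group should rotate outward, which forces the alkenyl arm inward and gives an out/in pair of termini that can only close trans. From A1, three operations (hydride reduction of both esters, double benzoylation, desilylation) would finish the synthesis. That is fewer than the six needed after the rearrangement in the chosen plan, so on steps after the key event the alternative is the better.
- Against it: both stereocentres of A2 vanish in A3. The absolute configuration of A1 would have to come entirely from the catalyst steering the sense of disrotation through one bound ester carbonyl, in a reaction class with few catalytic enantioselective examples. A3 carries an enol benzoate and a silyl enol ether, and A1 is an acid-sensitive dihydroarene beside a Lewis acid, so aromatisation competes. A2 with its Z enol benzoate is not trivial to make.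
- A point of nomenclature: with silyloxy out and benzoyloxy in, all three double bonds of A3 are Z by the sequence rules, because the ester outranks the chain carbon at C1. An E label at the silyloxy terminus would be a misnomer.
- Comparison: on structure, the alternative delivers the diene directly and is the better. On mechanism, both plans are thermally allowed pericyclic processes and equal in delivering the trans pair, but the chosen plan takes absolute configuration from the chiral pool and is the safer. On step economy, the alternative would be shorter if A2 were easy to reach.

**Alternative 2:** Three bonds are cut at once, C1–C6, C2–C3 and C4–C5, which takes the ring apart into the silicon-tethered enyne A5 and acetylene A6. Forward, [Rh(cod)2]BF4 with a BINAP ligand (monovalent rhodium) would join the alkyne, A6 and the tethered alkene in a [2+2+2] cycloaddition to A4, the carbocycle fused to a dioxasilinane.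
- In its favour: it is the most convergent plan, making the ring, the whole diene and three C–C bonds from achiral components at the final oxidation level. The trans pair would follow stereospecifically from the E alkene of A5, which is the equal of inheriting it from a sugar. After removal of the tether only the primary allylic hydroxyl needs benzoylation. On step count and redox economy this alternative is clearly the better.
- Against it: the alkene of A5 is an electron-rich, acyclic, 1,2-dioxygenated enol derivative, a reluctant partner for oxidative cyclisation. Alkyne trimerisation to arenes competes. The rhodacycle would carry β-oxygen substituents that can be eliminated. Enantioselection would rest wholly on the ligand. The Si–O–vinyl link of A5 is hydrolytically weak, and A4 is a cyclohexadiene exposed to a metal that can dehydrogenate it.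
- Comparison: on structure and step economy the alternative wins. On mechanism the chosen plan needs only heat and no cross-, chemo- or enantioselection, whereas the alternative needs all of these at once, so its risk is much higher.

**Alternative 3:** The cut is the central diene bond C2–C3. Forward, the open-chain bis(Z-vinyl iodide) A8, at high dilution with stoichiometric Ni(cod)2 and PPh3 (zerovalent nickel), would undergo two oxidative additions and a reductive elimination to A7.
- In its favour: the stereocentres are set before the ring exists and are spectators, which equals the chosen plan. The diene arrives at the final oxidation level with C7 already at the alcohol level, so no dehydrogenation and no carbonyl reduction follow. Only three operations would remain after ring closure; on that count the alternative is the better.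
- Against it: A8 needs two separately built, geometrically pure Z vinyl iodides, one of them trisubstituted, and this is where the step count would be spent. Stoichiometric air-sensitive nickel at high dilution scales poorly. Proto-deiodination and oligomerisation compete. The end-game would require oxidative removal of two 4-methoxybenzyl groups from an electron-rich cyclohexadiene that then bears allylic alcohols, which is the situation the chosen plan avoids.
- Comparison: on structure the alternative is the more direct. On mechanism the chosen plan is reagent-free and more robust. On overall step economy the two are expected to be similar, since the steps saved after the ring closure are spent on making A8.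

Key step: step 6

**Remarks on the chemistry (one line each)**
- Atom labels C1–C7 are those of the target; sugar positions are named as such.
- Assumption: 1 is bought as such (it is a catalogue compound).
- Structure check: 6 and 7 as listed are stereochemically consistent with 1 and with the target; the rearrangement does create one stereocentre (C1 of 7, S, formyl cis to the C5 oxygen), which step 8 removes.
- At 240 °C the solvent is above its boiling point, so step 6 is run in a sealed vessel.
- The 4-methoxybenzyl ether is cleaved at the dienal 10 and not after the carbonyl reduction, because a quinone oxidant is expected to dehydrogenate an electron-rich cyclohexa-1,3-diene and to oxidise its allylic alcohols.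
- The ether pair of 6 is kept by design: an ester on sugar O4 would become an allylic ester in 7 and could shift or eliminate at 240 °C, and the triisopropylsilyl group resists 1,2-migration while the neighbouring C5 hydroxyl is free in 11 and 12.

## Route

Step 1
Reactants: 1 D-glucal (1,5-anhydro-2-deoxy-D-arabino-hex-1-enitol)
Product: 2 1,5-anhydro-2-deoxy-4,6-O-[(R)-4-methoxybenzylidene]-D-arabino-hex-1-enitol
Conditions: 4-MeOC6H4CH(OMe)2, pyridinium p-toluenesulfonate (cat.), DMF, 40 °C, reduced pressure; then Et3N
Reagents that add atoms: 4-methoxybenzaldehyde dimethyl acetal, COc1ccc(C(OC)OC)cc1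
Why: Acid-catalysed transacetalisation; the trans-fused six-membered 1,3-dioxane across O4 and O6 is the thermodynamic product and places the aryl group equatorial, which fixes the acetal carbon as R. The weak pyridinium acid and continuous removal of methanol spare the acid-labile enol ether.

Step 2
Reactants: 2 1,5-anhydro-2-deoxy-4,6-O-[(R)-4-methoxybenzylidene]-D-arabino-hex-1-enitol
Product: 3 1,5-anhydro-2-deoxy-4,6-O-[(R)-4-methoxybenzylidene]-3-O-(triisopropylsilyl)-D-arabino-hex-1-enitol
Conditions: TIPSCl, imidazole, 4-(dimethylamino)pyridine (cat.), DMF, 40 °C
Reagents that add atoms: triisopropylsilyl chloride, CC(C)[Si](Cl)(C(C)C)C(C)C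
Why: Imidazole-promoted silylation of the only free hydroxyl, which is allylic and equatorial; acetal and enol ether are inert to these basic conditions.

Step 3
Reactants: 3 1,5-anhydro-2-deoxy-4,6-O-[(R)-4-methoxybenzylidene]-3-O-(triisopropylsilyl)-D-arabino-hex-1-enitol
Product: 4 1,5-anhydro-2-deoxy-4-O-(4-methoxybenzyl)-3-O-(triisopropylsilyl)-D-arabino-hex-1-enitol
Conditions: iBu2AlH (toluene solution), CH2Cl2, −78 → 0 °C; aqueous potassium sodium tartrate
Reagents that add atoms: none
Why: Regioselective reductive opening of a 4-methoxybenzylidene acetal by a Lewis-acidic hydride: aluminium binds the less hindered O6 (O4 is screened by the neighbouring silyl ether), the C–O6 bond ionises and hydride quenches the oxocarbenium ion. O4 is left as its 4-methoxybenzyl ether and the primary hydroxyl is freed.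

Step 4
Reactants: 4 1,5-anhydro-2-deoxy-4-O-(4-methoxybenzyl)-3-O-(triisopropylsilyl)-D-arabino-hex-1-enitol
Product: 5 (2S,3R,4R)-3-[(4-methoxybenzyl)oxy]-4-[(triisopropylsilyl)oxy]-3,4-dihydro-2H-pyran-2-carbaldehyde (the C6 aldehyde of 4)
Conditions: Dess–Martin periodinane, pyridine, CH2Cl2, 0 °C → rt; crude product used at once
Reagents that add atoms: none
Why: Dess–Martin oxidation of the primary alcohol under buffered, non-enolising conditions, chosen because 5 has an α-stereocentre and a β-alkoxy group; the enol ether, silyl ether and benzyl-type ether are not touched.

Step 5
Reactants: 5 (2S,3R,4R)-3-[(4-methoxybenzyl)oxy]-4-[(triisopropylsilyl)oxy]-3,4-dihydro-2H-pyran-2-carbaldehyde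
Product: 6 (2R,3R,4R)-2-ethenyl-3-[(4-methoxybenzyl)oxy]-4-[(triisopropylsilyl)oxy]-3,4-dihydro-2H-pyran (the 5-vinyl glycal)
Conditions: Ph3PCH3Br (slight excess over base), KN(SiMe3)2, THF, 0 °C; then 5, −78 → 0 °C
Reagents that add atoms: methyltriphenylphosphonium bromide, C[P+](c1ccccc1)(c1ccccc1)c1ccccc1.[Br-]
Why: Wittig methylenation; the unstabilised ylide, with no free amide base left, adds to the aldehyde faster than it deprotonates the α-carbon, so β-elimination of the ether should not compete. The configuration at sugar position 5 is not critical because this carbon becomes sp2 in step 6.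

Step 6
Reactants: 6 (2R,3R,4R)-2-ethenyl-3-[(4-methoxybenzyl)oxy]-4-[(triisopropylsilyl)oxy]-3,4-dihydro-2H-pyran
Product: 7 (1S,5R,6R)-5-[(4-methoxybenzyl)oxy]-6-[(triisopropylsilyl)oxy]cyclohex-3-ene-1-carbaldehyde
Conditions: o-C6H4Cl2 (degassed, dilute), sealed base-washed tube, 240 °C, 1–2 h
Reagents that add atoms: none
Why: Concerted [3,3]-sigmatropic (Claisen) rearrangement of the allyl vinyl ether formed by the ring enol ether and the vinyl group on sugar position 5: the enol ether β-carbon bonds to the vinyl terminus as the ring C–O bond breaks, so the formyl group and the new ring alkene appear together. The closest known reaction type is the thermal rearrangement of 2-vinyl-3,4-dihydro-2H-pyrans, including 3,4-di-O-alkylated 5-vinyl glycals, to cyclohex-3-ene-1-carbaldehydes at this temperature. The six-membered carbocycle is closed by the pericyclic C–C bond formation itself, through a boat-like six-centre transition state (a bicyclo[2.2.2]octane-like array) that the two-carbon tether enforces and that requires the half-chair with a pseudo-axial vinyl group. The one new stereocentre, C1 of 7, is set by the substrate: the vinyl terminus can reach the enol ether only on the ring face that carries it, which puts the formyl group cis to the C5 oxygen and trans to the C6 oxygen (1S); this centre is removed in step 8, so its control is not needed. C5 and C6 of 7 are sugar positions 4 and 3 and are not touched. The selectivity required is chemoselectivity, rearrangement without loss of the β-silyloxy group or of the allylic ether; it is secured by having only non-ionisable ethers on the oxygens, by a neutral, degassed, aprotic medium in base-washed glass, and by stopping at full conversion. Formation of the carbonyl group makes the change irreversible.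

Step 7
Reactants: 7 (1S,5R,6R)-5-[(4-methoxybenzyl)oxy]-6-[(triisopropylsilyl)oxy]cyclohex-3-ene-1-carbaldehyde
Product: 8 (5R,6S)-5-[(4-methoxybenzyl)oxy]-1-(phenylselanyl)-6-[(triisopropylsilyl)oxy]cyclohex-3-ene-1-carbaldehyde, either or both C1 epimers (C5 and C6 spatially as in 7; the 6S label is only a change of priority caused by selenium)
Conditions: N-(phenylseleno)phthalimide, L-prolinamide (20 mol %), CH2Cl2, 0 °C → rt; filtration through silica
Reagents that add atoms: N-(phenylseleno)phthalimide, O=C1N([Se]c2ccccc2)C(=O)c2ccccc21
Why: Enamine-mediated α-selenenylation of an aldehyde: the catalytic amine forms the enamine of 7, which attacks electrophilic selenium at C1. Neutral conditions without a metal enolate are chosen to keep the β-silyloxy group in place, and the configuration of the quaternary C1 does not matter because C1 becomes sp2 in step 8.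

Step 8
Reactants: 8 (5R,6S)-5-[(4-methoxybenzyl)oxy]-1-(phenylselanyl)-6-[(triisopropylsilyl)oxy]cyclohex-3-ene-1-carbaldehyde
Product: 10 (5R,6R)-5-[(4-methoxybenzyl)oxy]-6-[(triisopropylsilyl)oxy]cyclohexa-1,3-diene-1-carbaldehyde, via selenoxide 9 (not isolated)
Conditions: H2O2 (30 % aq.), pyridine, CH2Cl2, 0 °C → rt
Reagents that add atoms: none
Why: Oxidation of the selenide to the selenoxide followed by spontaneous syn elimination (selenoxide elimination). Elimination should go toward C2, whose hydrogens are allylic and lead to the conjugated dienal, and not toward C6, because selenoxides avoid eliminating toward an oxygen-bearing carbon; the pericyclic elimination needs no enolate, so the C6 ether is not at risk.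

Step 9
Reactants: 10 (5R,6R)-5-[(4-methoxybenzyl)oxy]-6-[(triisopropylsilyl)oxy]cyclohexa-1,3-diene-1-carbaldehyde
Product: 11 (5R,6R)-5-hydroxy-6-[(triisopropylsilyl)oxy]cyclohexa-1,3-diene-1-carbaldehyde
Conditions: DDQ, CH2Cl2 / aqueous NaH2PO4–Na2HPO4 buffer (pH 7), 0 °C
Reagents that add atoms: none
Why: Oxidative cleavage of a 4-methoxybenzyl ether by DDQ (hydride abstraction at the electron-rich benzylic carbon, hydrolysis of the oxocarbenium ion). The diene is conjugated to the formyl group at this stage and therefore a poor hydride donor, and no allylic alcohol activated toward the quinone is present.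

Step 10
Reactants: 11 (5R,6R)-5-hydroxy-6-[(triisopropylsilyl)oxy]cyclohexa-1,3-diene-1-carbaldehyde
Product: 12 (1R,6R)-5-(hydroxymethyl)-6-[(triisopropylsilyl)oxy]cyclohexa-2,4-dien-1-ol
Conditions: NaBH4, CeCl3·7H2O, MeOH, −78 → −40 °C; aqueous NH4Cl
Reagents that add atoms: none
Why: Luche reduction: the cerium salt directs hydride to the carbonyl carbon (1,2-addition) and keeps the medium non-basic, so neither conjugate reduction nor silyl migration to the free C5 hydroxyl is expected at low temperature.

Step 11
Reactants: 12 (1R,6R)-5-(hydroxymethyl)-6-[(triisopropylsilyl)oxy]cyclohexa-2,4-dien-1-ol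
Product: 13 [(5R,6R)-5-(benzoyloxy)-6-[(triisopropylsilyl)oxy]cyclohexa-1,3-dien-1-yl]methyl benzoate
Conditions: BzCl (excess), pyridine, 4-(dimethylamino)pyridine (cat.), CH2Cl2, 0 °C → rt
Reagents that add atoms: benzoyl chloride, O=C(Cl)c1ccccc1
Why: Nucleophile-catalysed O-acylation of the primary and the secondary allylic hydroxyl in one operation. The silyl ether blocks O6, and acylation is much faster than any silyl shift under these weakly basic conditions.

Step 12
Reactants: 13 [(5R,6R)-5-(benzoyloxy)-6-[(triisopropylsilyl)oxy]cyclohexa-1,3-dien-1-yl]methyl benzoate
Product: 14 [(5R,6R)-5-(benzoyloxy)-6-hydroxycyclohexa-1,3-dien-1-yl]methyl benzoate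
Conditions: HF·pyridine, pyridine, THF, 0 °C → rt
Reagents that add atoms: none
Why: Fluoride-induced cleavage of the silyl ether in a mildly acidic, pyridine-buffered medium. Under these conditions base-promoted 1,2-migration of the C5 benzoate to O6 and base-induced elimination are avoided, and both stereocentres are untouched.

## Compound list

1 | D-glucal (1,5-anhydro-2-deoxy-D-arabino-hex-1-enitol) | OC[C@H]1OC=C[C@@H](O)[C@@H]1O | starting material
2 | 1,5-anhydro-2-deoxy-4,6-O-[(R)-4-methoxybenzylidene]-D-arabino-hex-1-enitol | COc1ccc([C@@H]2OC[C@H]3OC=C[C@@H](O)[C@@H]3O2)cc1 | intermediate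
3 | 1,5-anhydro-2-deoxy-4,6-O-[(R)-4-methoxybenzylidene]-3-O-(triisopropylsilyl)-D-arabino-hex-1-enitol | COc1ccc([C@@H]2OC[C@H]3OC=C[C@@H](O[Si](C(C)C)(C(C)C)C(C)C)[C@@H]3O2)cc1 | intermediate
4 | 1,5-anhydro-2-deoxy-4-O-(4-methoxybenzyl)-3-O-(triisopropylsilyl)-D-arabino-hex-1-enitol | OC[C@H]1OC=C[C@@H](O[Si](C(C)C)(C(C)C)C(C)C)[C@@H]1OCc1ccc(OC)cc1 | intermediate
5 | (2S,3R,4R)-3-[(4-methoxybenzyl)oxy]-4-[(triisopropylsilyl)oxy]-3,4-dihydro-2H-pyran-2-carbaldehyde | O=C[C@H]1OC=C[C@@H](O[Si](C(C)C)(C(C)C)C(C)C)[C@@H]1OCc1ccc(OC)cc1 | intermediate
6 | (2R,3R,4R)-2-ethenyl-3-[(4-methoxybenzyl)oxy]-4-[(triisopropylsilyl)oxy]-3,4-dihydro-2H-pyran | C=C[C@H]1OC=C[C@@H](O[Si](C(C)C)(C(C)C)C(C)C)[C@@H]1OCc1ccc(OC)cc1 | intermediate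
7 | (1S,5R,6R)-5-[(4-methoxybenzyl)oxy]-6-[(triisopropylsilyl)oxy]cyclohex-3-ene-1-carbaldehyde | O=C[C@H]1CC=C[C@@H](OCc2ccc(OC)cc2)[C@@H]1O[Si](C(C)C)(C(C)C)C(C)C | intermediate
8 | (5R,6S)-5-[(4-methoxybenzyl)oxy]-1-(phenylselanyl)-6-[(triisopropylsilyl)oxy]cyclohex-3-ene-1-carbaldehyde (C1 epimers) | O=CC1([Se]c2ccccc2)CC=C[C@@H](OCc2ccc(OC)cc2)[C@@H]1O[Si](C(C)C)(C(C)C)C(C)C | intermediate
9 | (5R,6S)-5-[(4-methoxybenzyl)oxy]-1-(phenylseleninyl)-6-[(triisopropylsilyl)oxy]cyclohex-3-ene-1-carbaldehyde (selenoxide of 8) | O=CC1([Se](=O)c2ccccc2)CC=C[C@@H](OCc2ccc(OC)cc2)[C@@H]1O[Si](C(C)C)(C(C)C)C(C)C | intermediate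
10 | (5R,6R)-5-[(4-methoxybenzyl)oxy]-6-[(triisopropylsilyl)oxy]cyclohexa-1,3-diene-1-carbaldehyde | O=CC1=CC=C[C@@H](OCc2ccc(OC)cc2)[C@@H]1O[Si](C(C)C)(C(C)C)C(C)C | intermediate
11 | (5R,6R)-5-hydroxy-6-[(triisopropylsilyl)oxy]cyclohexa-1,3-diene-1-carbaldehyde | O=CC1=CC=C[C@@H](O)[C@@H]1O[Si](C(C)C)(C(C)C)C(C)C | intermediate
12 | (1R,6R)-5-(hydroxymethyl)-6-[(triisopropylsilyl)oxy]cyclohexa-2,4-dien-1-ol | OCC1=CC=C[C@@H](O)[C@@H]1O[Si](C(C)C)(C(C)C)C(C)C | intermediate
13 | [(5R,6R)-5-(benzoyloxy)-6-[(triisopropylsilyl)oxy]cyclohexa-1,3-dien-1-yl]methyl benzoate | O=C(OCC1=CC=C[C@@H](OC(=O)c2ccccc2)[C@@H]1O[Si](C(C)C)(C(C)C)C(C)C)c1ccccc1 | intermediate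
14 | [(5R,6R)-5-(benzoyloxy)-6-hydroxycyclohexa-1,3-dien-1-yl]methyl benzoate | O=C(OCC1=CC=C[C@@H](OC(=O)c2ccccc2)[C@@H]1O)c1ccccc1 | target

## Step count and least certain steps

Total step count: 12. Longest linear sequence: 12 steps (1 → 14; the route is fully linear).

**Step 6 (key step).** What may go wrong: thermal loss of the silyloxy group β to the new formyl group, followed by loss of the second ether and aromatisation. Conversion may also be slow, because the reactive half-chair with a pseudo-axial vinyl group is sparsely populated and the silyloxy group, which is cis to the vinyl group, crowds the forming bond. Fallback: starting from 6, the same [3,3] shift is promoted with iBu3Al in toluene at 20–50 °C. The aluminium reagent binds the ring oxygen, lowers the barrier and reduces the aldehyde as it forms by β-hydride transfer, so the primary alcohol [(1R,5R,6R)-5-[(4-methoxybenzyl)oxy]-6-[(triisopropylsilyl)oxy]cyclohex-3-en-1-yl]methanol F1 should be obtained without the aldehyde ever being heated. Oxidation of F1 with Dess–Martin periodinane and pyridine at room temperature returns to the route at 7.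

**Step 7.** What may go wrong: expulsion of the C6 silyloxy group through the enamine (an E1cB-type elimination) followed by aromatisation, or slow enamine formation at the α-branched aldehyde. Fallback: starting from 7, soft enolisation with triethylsilyl triflate and Et3N in CH2Cl2 at −78 °C should give the silyl enol ether triethyl{[(5R,6R)-5-[(4-methoxybenzyl)oxy]-6-[(triisopropylsilyl)oxy]cyclohex-3-en-1-ylidene]methoxy}silane F2. F2 is treated with PhSeCl at −78 °C; no amine-bound or metal enolate is involved, and the route is rejoined at 8.

**Step 9.** What may go wrong: oxidation beyond ether cleavage, either hydride abstraction from the ring leading to aromatisation or oxidation of the freed allylic hydroxyl. Fallback: starting from 10, a non-oxidative dealkylation with MgBr2·OEt2 and Me2S in CH2Cl2 (Lewis-acid activation of the ether oxygen and attack of the sulfide at the benzylic carbon) should give 11 directly. This replaces a redox process by a substitution and makes no new compound (F0).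

**Step 12.** What may go wrong: slow cleavage of the hindered secondary silyl ether, during which acyl migration from O5 to O6 or acid-promoted aromatisation can set in. Fallback: starting from 12, the silyl group is removed first with Bu4NF in THF (no ester is present, so basic fluoride is harmless) to give the triol (1R,2R)-3-(hydroxymethyl)cyclohexa-3,5-diene-1,2-diol F3. F3 is then benzoylated with two equivalents of benzoyl chloride and 2,4,6-collidine at −40 °C, relying on the primary hydroxyl and the less hindered C5 hydroxyl reacting before the flanked C6 hydroxyl. This rejoins the route at 14.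

## Further compounds

F1 | step 6 | [(1R,5R,6R)-5-[(4-methoxybenzyl)oxy]-6-[(triisopropylsilyl)oxy]cyclohex-3-en-1-yl]methanol | OC[C@H]1CC=C[C@@H](OCc2ccc(OC)cc2)[C@@H]1O[Si](C(C)C)(C(C)C)C(C)C
F2 | step 7 | triethyl{[(5R,6R)-5-[(4-methoxybenzyl)oxy]-6-[(triisopropylsilyl)oxy]cyclohex-3-en-1-ylidene]methoxy}silane (E/Z mixture) | CC[Si](CC)(CC)OC=C1CC=C[C@@H](OCc2ccc(OC)cc2)[C@@H]1O[Si](C(C)C)(C(C)C)C(C)C
F0 | step 9 | none | none
F3 | step 12 | (1R,2R)-3-(hydroxymethyl)cyclohexa-3,5-diene-1,2-diol | OCC1=CC=C[C@@H](O)[C@@H]1O
A1 | alternative 1 | methyl (5R,6R)-5-(benzoyloxy)-6-[(tert-butyldimethylsilyl)oxy]cyclohexa-1,3-diene-1-carboxylate | COC(=O)C1=CC=C[C@@H](OC(=O)c2ccccc2)[C@@H]1O[Si](C)(C)C(C)(C)C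
A2 | alternative 1 | methyl cis-3-[(Z)-2-(benzoyloxy)ethenyl]-4-[(tert-butyldimethylsilyl)oxy]cyclobut-1-ene-1-carboxylate (racemic, one enantiomer drawn) | COC(=O)C1=C[C@H](/C=C\OC(=O)c2ccccc2)[C@@H]1O[Si](C)(C)C(C)(C)C
A3 | alternative 1 | methyl (2Z,3Z,5Z)-6-(benzoyloxy)-2-{[(tert-butyldimethylsilyl)oxy]methylidene}hexa-3,5-dienoate | CC(C)(C)[Si](C)(C)O/C=C(\C(=O)OC)/C=C\C=C/OC(=O)c1ccccc1
A4 | alternative 2 | (8R,8aR)-2,2-diisopropyl-8,8a-dihydro-4H-benzo[d][1,3,2]dioxasilin-8-yl benzoate | CC(C)[Si]1(C(C)C)OCC2=CC=C[C@@H](OC(=O)c3ccccc3)[C@@H]2O1
A5 | alternative 2 | (E)-2-{[diisopropyl(prop-2-yn-1-yloxy)silyl]oxy}ethenyl benzoate | C#CCO[Si](C(C)C)(C(C)C)O/C=C/OC(=O)c1ccccc1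
A6 | alternative 2 | acetylene | C#C
A7 | alternative 3 | (5R,6R)-5-[(4-methoxybenzyl)oxy]-1-{[(4-methoxybenzyl)oxy]methyl}-6-[(triethylsilyl)oxy]cyclohexa-1,3-diene | COc1ccc(COCC2=CC=C[C@@H](OCc3ccc(OC)cc3)[C@@H]2O[Si](CC)(CC)CC)cc1
A8 | alternative 3 | (1Z,3R,4R,5Z)-1,6-diiodo-4-[(4-methoxybenzyl)oxy]-2-{[(4-methoxybenzyl)oxy]methyl}-3-[(triethylsilyl)oxy]hexa-1,5-diene | I/C=C(/COCc1ccc(OC)cc1)\[C@@H](O[Si](CC)(CC)CC)[C@H](OCc1ccc(OC)cc1)/C=C\I
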